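The runs were computed for substances that don't exist; scatter was added.

The green run, charged at 1.9 M of starting material, stands close to the south-east flask, so I read what I can from it.

| flask | starting material | remark | time |
|---|---|---|---|
| green | 1.9 M | run made earlier |  |
| north | 1.5 M |  | 2.5 d |
| south-east | 2.0 M |  | 2.5 d |
| south-west | 3.0 M |  | 2.5 d |

green run (percent of the starting material charged)

| time / h | ring / % | open dimer / % | over-reaction product / % |
|---|---|---|---|
| 6.00 | 25.7 | 47.4 | 2.4 |
| 12.0 | 33.1 | 48.8 | 4.4 |
| 20.0 | 36.7 | 47.3 | 7.1 |
| 25.0 | 37.5 | 41.9 | 12.6 |
| 30.0 | 37.5 | 41.4 | 15.2 |
| 40.0 | 37.8 | 35.8 | 20.2 |

(each reading ± 1 percentage point)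

1. share of ring in all that became ring or open dimer or over-reaction product for north, south-east, south-west, in this order
2. how that number moves from the first to the last of them (falls, then rises / rises, then falls / falls all the way / hardly changes / rises all the way)

- percentages count the starting material that a species holds: one open dimer counts as two
- "hardly changes" means that all values lie within two and a half points (for a concentration: within two and a half percent of the largest)

I can turn two settings, and the first is the charge. By hand, if ring forms from one molecule and open dimer from two, a stronger charge should lower the share of ring, the selectivity for ring. The green run at 6.00 h already holds more open dimer, 47.4 %, than ring, 25.7 %.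

The second setting is time, which I solve at both ends and then join. Across the green readings the share climbs, from 34.0 % at 6.00 h to 40.3 % at 40.0 h. For the time beyond those readings, I suppose that over-reaction product comes from ring, so each bit of it leaves the top of the fraction and stays in the bottom.

The join is a reading from green between 20.0 h and 40.0 h: over-reaction product gains 13 percentage points while ring stands near 37.8 %. That gives 0.0176 h⁻¹ for the leak, the over-reaction product gained per hour for each part of ring present.

I treat south-east as green's twin. In the 20.0 h up to 2.5 d, with ring held at its last green reading, my estimate is that the leak takes about 13 points from ring in south-east. On my supposition, ring in green took in 14 points between 20.0 h and 40.0 h. If that inflow follows open dimer, it now brings 11 points, less than the drain. Ring in south-east then ends near 35.3 % by this estimate, and with the total held at its green value of 40.0 h my share for south-east is 37.6 %.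

The forecast gives 45 %, 40 % and 32 %, and says the share falls all the way. Where I suppose otherwise, it says: “The over-reaction product comes from the dimer”. We agree on the direction, but for south-east it stands higher than mine.

The flasks give 38.5 %, 37.0 % and 34.5 %: the share falls all the way.

    starting material → ring (k = 2.40 × 10⁻⁵ s⁻¹)
    2 starting material ⇌ open dimer (K = 4.60 L mol⁻¹, k = 2.00 × 10⁻⁵ L mol⁻¹ s⁻¹)
    ring → over-reaction product (k = 4.40 × 10⁻⁶ s⁻¹)

In north, with each step taken net, ring is made 3.61 times faster than it is used up at 0.384 d, but at 2.50 d that ratio is 0.680. From 1.25 d to 2.50 d in north, the leak on the mean ring gives 20 points of over-reaction product, and the flask gains 19 points. In south-west over the same time, the leak gives 17 points, and the flask gains 16 points.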